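(The runs were computed for an exercise, and the scatter is random.)

Links are the product of these flasks, and what matters is the share of the first end groups that reaches them.

| setting | gamma | theta | flask |
|---|---|---|---|
| first end groups | 0.050 M | 0.20 M | 0.10 M |
| second end groups | 1.05 equiv (in portions, 3) | 1.05 equiv (in portions, 3) | 1.05 equiv (in portions, 3) |
| remark | run made earlier; portions every 4.0 h | run made earlier; portions every 4.0 h | the portions of second end groups follow each other after 4.0 h, the first at the start |
| time |  |  | 15 d |

- gamma (time / d: first end groups / %, links / %): 2.50: 0.2, 76.8; 5.00: 0.1, 76.2; 8.00: 0, 76.4; 10.0: 0, 76.8; 12.0: 0.3, 77.1; 15.0: 0.3, 76.6; 20.0: 0, 76.3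
- theta (time / d: first end groups / %, links / %): 2.50: 0.2, 59.6; 5.00: 0, 59.7; 8.00: 0.5, 60.2; 10.0: 0.2, 60.5; 12.0: 0, 59.5; 15.0: 0, 59.6; 20.0: 0, 59.8

(readings scatter by 0.3 percentage points)

- the state of affairs at 15 d: stopped, and by what, or still going (all of the first end groups has reacted / the second end groups has run out first / it is still moving)
- share of the first end groups used up at 15 d
- links at 15 d, in percent of the first end groups charged

- the reaction counts as stopped when no species that holds the first end groups changes by six tenths of a point or more over the second half of the time

In both runs the first end groups read 0.2% and 0.2% at 2.50 d, within the scatter of 0.3 percentage points around zero, so I expected the flask to finish well before 15 d. Two amounts then remain: first end groups in links and first end groups lost elsewhere. Their ratio ρ is a ratio of final amounts, first end groups lost over first end groups in links, and it is the inverse of a selectivity. With links averaged at 76.6% and 59.8%, ρ was 0.305 in the gamma run and 0.671 in the theta run. The flask's 0.10 M is the geometric mean of the two concentrations. If ρ follows a power of concentration, whatever the exponent, the flask's loss ratio is the geometric mean of the two ratios, 0.453, which gave links at 68.8%. Both runs held the equivalents fixed, so I assumed that at fixed concentration ρ falls inversely with them.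

The forecast said all of the first end groups has reacted, with 100% used up and links at 69%, between 66% and 72%: “Links fall as concentration rises, so a side path of higher order competes.” It fitted an exponent; I used none.

The flask gave: all of the first end groups has reacted, 100% used up, links at 69.1%.

    first end groups + second end groups → links + by-product (k = 13.9 L mol⁻¹ h⁻¹)
    first end groups + links → side product (k = 0.365 L mol⁻¹ h⁻¹)
    2 first end groups → homo dimer (k = 0.618 L mol⁻¹ h⁻¹)

The flask's ρ came out at 0.447 against my 0.453, with first end groups the limiting reagent, 0% left against 30% of the second end groups. At 0.843 equiv or 1.33 equiv of second end groups, links had moved by 5 points, which put them outside the forecast's range. For the neighbouring flask with 2.60 equiv, scaling 0.453 gave 0.183, so links at 84.5%. That neighbouring flask gave links at 86.5%, a loss ratio of 0.156.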